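**Retrosynthetic overview**
- The target comes from methylenation of keto diacetate 18, whose two bicyclic halves are built one after the other on the two arms of the C2-symmetric bibenzyl tetraepoxide 8.
- Each half: a bis-epoxide cascade (oxepane first, then cyclohexane) is terminated by ipso attack of a 1,2-dimethoxyarene carbon, which dearomatizes that ring to a cyclohexadienone. KMnO4/NaIO4 then excises three former arene carbons, and decarboxylation leaves the ring ketone and its α-C–H.
- Symmetry is broken by closing one arm only. That half is taken to the tertiary/secondary diacetate before the second arm is closed, so the last-formed hydroxyl is the only free one.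
- Tetraepoxide 8 comes from Shi epoxidation of tetraene 7, made from 2,3-dimethoxytoluene by chloromethylation, reductive coupling of two molecules, and twofold benzylic geranylation.
- Ring order: oxepane then cyclohexane of the acetate half; oxepane then cyclohexane of the methylene half.

Assumption: locants follow the squalene-type chain of the target (methylene half C2–C11 with C10=CH2, linker C12–C13, acetate half C14–C23 with C15(Me)OAc and C22–OAc; target = 3R,6R,7R,11S,14R,15S,18R,19R,22R), and the D-fructose-derived Shi ketone is taken to give the R-configured epoxides on (E)-trisubstituted olefins.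

**Step 1**
Reactants: 1 2,3-dimethoxytoluene
Product: 2 1-(chloromethyl)-3,4-dimethoxy-2-methylbenzene
Conditions: (CH2O)n, HCl (gas), 1,4-dioxane, 15 °C
Reagents that add atoms: formaldehyde (as paraformaldehyde), C=O; hydrogen chloride, Cl
Why: Blanc chloromethylation (electrophilic aromatic substitution) goes to the free position para to the unhindered methoxy group and ortho to the methyl group, the flanked methoxy group being twisted out of conjugation; no stereocentre is formed.

**Step 2**
Reactants: 2 1-(chloromethyl)-3,4-dimethoxy-2-methylbenzene (2 equiv)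
Product: 4 1,2-bis(3,4-dimethoxy-2-methylphenyl)ethane, via (3,4-dimethoxy-2-methylbenzyl)magnesium chloride 3 (not isolated)
Conditions: Mg (0.55 equiv), THF, 45 °C
Reagents that add atoms: benzylic chloride 2 (second molecule), Cc1c(CCl)ccc(OC)c1OC
Why: Wurtz-type reductive homocoupling, in which the benzylic Grignard reagent 3 formed from one molecule of 2 is alkylated by a second molecule of the electron-rich benzylic chloride, joins two aryl units through the C12–C13 linker.

**Step 3**
Reactants: 4 1,2-bis(3,4-dimethoxy-2-methylphenyl)ethane; 5 geranyl bromide [(2E)-1-bromo-3,7-dimethylocta-2,6-diene] (2 equiv)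
Product: 7 1,2-bis{2-[(3E)-4,8-dimethylnona-3,7-dien-1-yl]-3,4-dimethoxyphenyl}ethane, via dipotassium bis-benzylic dianion 6 (not isolated)
Conditions: n-BuLi, KOt-Bu, 2,2,6,6-tetramethylpiperidine (2.4 equiv each), THF, −78 °C; then 5 (2.4 equiv), −78 → 20 °C
Reagents that add atoms: geranyl bromide 5 (second molecule), CC(C)=CCC/C(C)=C/CBr
Why: Lateral (benzylic) metalation with the mixed n-BuLi/KOt-Bu/amine base equilibrates to the primary benzylic potassium species at each aryl methyl group (ortho to OMe) in preference to ring or linker positions, and SN2 alkylation at the primary allylic carbon of two molecules of 5 keeps the E-olefins and installs the C8–C2 and C17–C23 chains.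

**Step 4**
Reactants: 7 the tetraene
Product: 8 (3R,6R,7R,18R,19R,22R)-tetraepoxide, i.e. 1,2-bis{3,4-dimethoxy-2-[2-((2R,3R)-3-methyl-3-{2-[(2R)-3,3-dimethyloxiran-2-yl]ethyl}oxiran-2-yl)ethyl]phenyl}ethane
Conditions: D-fructose-derived Shi ketone (30 mol % per olefin), KHSO5 (as 2KHSO5·KHSO4·K2SO4), K2CO3, Bu4NHSO4, MeCN/CH2(OMe)2/aq. Na2B4O7 (pH 10.5), 0 °C
Reagents that add atoms: potassium peroxymonosulfate, [K+].[O-]S(=O)(=O)OO
Why: Shi asymmetric epoxidation (chiral dioxirane, spiro transition state) attacks all four (E)-trisubstituted olefins on the same face and sets C3, C6, C7, C18, C19 and C22 as R, while the arenes are inert at 0 °C.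

**Step 5**
Reactants: 8 the tetraepoxide
Product: 10 mono-cyclized dienone alcohol [acetate-half (18R,19R,22R)-22-hydroxy trans-fused oxepane/cyclohexane whose C14–C15 bond belongs to a 2-methoxycyclohexa-2,5-dienone (C14 = sp3 carbon bearing the linker, configuration open; C15 = dienone C3), joined through C13H2–C12H2 to the unchanged aryl bis-epoxide arm], via methoxy-oxocarbenium triflate 9 (not isolated)
Conditions: TMSOTf (1.0 equiv), 2,6-di-tert-butyl-4-methylpyridine, CH2Cl2, −78 °C; aq. NaHCO3; then K2CO3 (cat.), MeOH, 0 °C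
Reagents that add atoms: water, O
Why: Proposed new method: TMSOTf silylates one terminal epoxide, the neighbouring epoxide oxygen opens it at the tertiary carbon (endo mode, oxepane) to an epoxonium ion, and the aromatic carbon para to a methoxy group and ortho to the tether (the carbon carrying the linker; the other ortho position is blocked by OMe) attacks the tertiary epoxonium carbon C19 with inversion through the chair-like six-ring transition state of arene-terminated epoxy-polyene cyclizations; because that carbon is already substituted the arenium ion cannot lose a proton and persists as oxocarbenium triflate 9, which water hydrolyses to the cross-conjugated dienone, so the ring is dearomatized; C22 (R) and C18 (R) keep the epoxide configuration, C19 (R) arises by inversion and the E-olefin gives the trans ring fusion; with one equivalent of TMSOTf one arm reacts on average (about 1:2:1 recovered 8 : 10 : doubly cyclized material), which breaks the C2 symmetry; closest known reaction types are the TMSOTf-promoted tandem oxa-/carbacyclization of bis-epoxides terminated by alkenes or enol silanes and the ipso-Friedel–Crafts dearomatization of para-alkyl anisoles and phenols.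

**Step 6**
Reactants: 10 the mono-cyclized dienone alcohol
Product: 12 keto alcohol [(14R,18R,19R,22R)-15-oxo-22-hydroxy bicycle with C14–H, joined through the linker to the aryl bis-epoxide arm], via β-keto acid 11 (not isolated)
Conditions: KMnO4 (10 mol %), NaIO4 (8 equiv), K2CO3, t-BuOH/H2O, 20 °C; NaH2PO4 to pH 6, 45 °C; then K2CO3, MeOH, 20 °C
Reagents that add atoms: potassium permanganate, [K+].[O-][Mn](=O)(=O)=O; sodium periodate, [Na+].[O-]I(=O)(=O)=O
Why: Lemieux–von Rudloff oxidative cleavage of both dienone C=C bonds (the dimethoxyarene and the trisubstituted epoxides survive the buffered medium) turns C15 into the ketone and C14 into a β-keto acid that loses CO2 at pH 6, and K2CO3/MeOH then equilibrates C14–H to the equatorial, thermodynamically preferred side chain (14R).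

**Step 7**
Reactants: 12 the keto alcohol
Product: 14 diacetate [(14R,15S,18R,19R,22R)-15-acetoxy-15-methyl-22-acetoxy bicycle joined to the aryl bis-epoxide arm], via dilithium dialkoxide 13 (not isolated)
Conditions: MeLi (3 equiv), THF, −78 °C; then Ac2O (6 equiv), DMAP (0.2 equiv), −78 → 20 °C
Reagents that add atoms: methyllithium, [Li]C; acetic anhydride, CC(=O)OC(C)=O
Why: 1,2-Addition from the equatorial direction (the axial face is blocked by the syn-axial C19 methyl) gives the axial alkoxide and equatorial methyl (15S), and O-acylation of both lithium alkoxides in the same flask gives the tertiary and secondary acetates; the epoxides do not react with MeLi at −78 °C.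

**Step 8**
Reactants: 14 the diacetate
Product: 16 dienone diacetate alcohol [acetate half complete; methylene-half (3R,6R,7R)-3-hydroxy bicycle whose C11–C10 bond belongs to a 2-methoxycyclohexa-2,5-dienone, C11 configuration open], via methoxy-oxocarbenium triflate 15 (not isolated)
Conditions: TMSOTf (1.3 equiv), 2,6-di-tert-butyl-4-methylpyridine, CH2Cl2, −78 °C; aq. NaHCO3; then AcOH/THF/H2O, 20 °C
Reagents that add atoms: water, O
Why: Proposed new method: the same epoxide-opening/ipso-Friedel–Crafts dearomatizing cascade as in step 5 on the remaining arm, the secondary and the non-allylic tertiary acetate not being ionized at −78 °C beside the hindered pyridine; C3 (R), C7 (R) and C6 (R) are set as before and dilute acetic acid frees the new C3 hydroxyl from its TMS ether, so it is the only free hydroxyl; closest known reaction types as in step 5.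

**Step 9**
Reactants: 16 the dienone diacetate alcohol
Product: 18 keto diacetate alcohol [(3R,6R,7R,11R)-10-oxo-3-hydroxy bicycle linked to the (14R,15S,18R,19R,22R)-diacetate half], via β-keto acid 17 (not isolated)
Conditions: KMnO4 (10 mol %), NaIO4 (8 equiv), NaHCO3, t-BuOH/H2O, 20 °C; NaH2PO4 to pH 6, 45 °C; then DBU, CH2Cl2, 20 °C
Reagents that add atoms: potassium permanganate, [K+].[O-][Mn](=O)(=O)=O; sodium periodate, [Na+].[O-]I(=O)(=O)=O
Why: The same Lemieux–von Rudloff cleavage and β-keto acid decarboxylation as in step 6 (acetates are stable at pH 6–8) gives the C10 ketone, and DBU equilibrates C11 to the equatorial side chain without touching the esters.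

**Step 10**
Reactants: 18 the keto diacetate alcohol
Product: 19 target, (3R,6R,7R,11S,14R,15S,18R,19R,22R)
Conditions: Zn, CH2Br2, TiCl4, THF/CH2Cl2, 0 → 20 °C
Reagents that add atoms: dibromomethane, BrCBr
Why: Takai–Lombardo methylenation with a non-basic gem-dimetallic CH2 reagent converts the C10 ketone into the exocyclic methylene without epimerizing C11 or attacking the acetates, the free hydroxyl only consuming reagent.

**Compound list**
1 | 2,3-dimethoxytoluene | Cc1cccc(OC)c1OC | starting material
2 | 1-(chloromethyl)-3,4-dimethoxy-2-methylbenzene | Cc1c(CCl)ccc(OC)c1OC | intermediate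
3 | (3,4-dimethoxy-2-methylbenzyl)magnesium chloride | Cc1c(C[Mg]Cl)ccc(OC)c1OC | intermediate
4 | 1,2-bis(3,4-dimethoxy-2-methylphenyl)ethane | Cc1c(CCc2ccc(OC)c(OC)c2C)ccc(OC)c1OC | intermediate
5 | geranyl bromide | CC(C)=CCC/C(C)=C/CBr | starting material
6 | dipotassium bis-benzylic dianion of 4 | [K+].[K+].[CH2-]c1c(CCc2ccc(OC)c(OC)c2[CH2-])ccc(OC)c1OC | intermediate
7 | 1,2-bis{2-[(3E)-4,8-dimethylnona-3,7-dien-1-yl]-3,4-dimethoxyphenyl}ethane | CC(C)=CCC/C(C)=C/CCc1c(OC)c(OC)ccc1CCc1ccc(OC)c(OC)c1CC/C=C(\C)CCC=C(C)C | intermediate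
8 | (3R,6R,7R,18R,19R,22R)-tetraepoxide of 7 | CC1(C)O[C@@H]1CC[C@@]1(C)O[C@@H]1CCc1c(OC)c(OC)ccc1CCc1ccc(OC)c(OC)c1CC[C@H]1O[C@]1(C)CC[C@H]1OC1(C)C | intermediate
9 | methoxy-oxocarbenium triflate, 22-O-TMS ether (C14 undefined) | CC1(C)O[C@@H]1CC[C@@]1(C)O[C@@H]1CCc1c(OC)c(OC)ccc1CCC12C=CC(=[O+]C)C(OC)=C1CC[C@H]3OC(C)(C)[C@H](O[Si](C)(C)C)CC[C@@]32C.[O-]S(=O)(=O)C(F)(F)F | intermediate
10 | mono-cyclized dienone alcohol (C14 undefined) | CC1(C)O[C@@H]1CC[C@@]1(C)O[C@@H]1CCc1c(OC)c(OC)ccc1CCC12C=CC(=O)C(OC)=C1CC[C@H]3OC(C)(C)[C@H](O)CC[C@@]32C | intermediate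
11 | β-keto acid at C14 (C14 undefined) | O=C1CC[C@H]2OC(C)(C)[C@H](O)CC[C@]2(C)C1(C(=O)O)CCc1ccc(OC)c(OC)c1CC[C@H]1O[C@]1(C)CC[C@H]1OC1(C)C | intermediate
12 | keto alcohol (15-oxo, 22-hydroxy; arene arm with bis-epoxide) | O=C1CC[C@H]2OC(C)(C)[C@H](O)CC[C@]2(C)[C@H]1CCc1ccc(OC)c(OC)c1CC[C@H]1O[C@]1(C)CC[C@H]1OC1(C)C | intermediate
13 | dilithium 15,22-dialkoxide | [Li+].[Li+].[O-][C@@]1(C)CC[C@H]2OC(C)(C)[C@H]([O-])CC[C@]2(C)[C@H]1CCc1ccc(OC)c(OC)c1CC[C@H]1O[C@]1(C)CC[C@H]1OC1(C)C | intermediate
14 | 15,22-diacetate (arene arm with bis-epoxide) | CC(=O)O[C@@]1(C)CC[C@H]2OC(C)(C)[C@H](OC(C)=O)CC[C@]2(C)[C@H]1CCc1ccc(OC)c(OC)c1CC[C@H]1O[C@]1(C)CC[C@H]1OC1(C)C | intermediate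
15 | methoxy-oxocarbenium triflate of the second closure, 3-O-TMS ether (C11 undefined) | CC(=O)O[C@@]1(C)CC[C@H]2OC(C)(C)[C@H](OC(C)=O)CC[C@]2(C)[C@H]1CCC12C=CC(=[O+]C)C(OC)=C1CC[C@H]3OC(C)(C)[C@H](O[Si](C)(C)C)CC[C@@]32C.[O-]S(=O)(=O)C(F)(F)F | intermediate
16 | dienone diacetate alcohol (C11 undefined) | CC(=O)O[C@@]1(C)CC[C@H]2OC(C)(C)[C@H](OC(C)=O)CC[C@]2(C)[C@H]1CCC12C=CC(=O)C(OC)=C1CC[C@H]3OC(C)(C)[C@H](O)CC[C@@]32C | intermediate
17 | β-keto acid at C11 (C11 undefined) | CC(=O)O[C@@]1(C)CC[C@H]2OC(C)(C)[C@H](OC(C)=O)CC[C@]2(C)[C@H]1CCC1(C(=O)O)[C@@]2(C)CC[C@@H](O)C(C)(C)O[C@@H]2CCC1=O | intermediate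
18 | keto diacetate alcohol (10-oxo) | CC(=O)O[C@@]1(C)CC[C@H]2OC(C)(C)[C@H](OC(C)=O)CC[C@]2(C)[C@H]1CC[C@@H]1[C@@]2(C)CC[C@@H](O)C(C)(C)O[C@@H]2CCC1=O | intermediate
19 | CNP0412606.2 | C=C1CC[C@H]2OC(C)(C)[C@H](O)CC[C@]2(C)[C@H]1CC[C@@H]1[C@@]2(C)CC[C@@H](OC(C)=O)C(C)(C)O[C@@H]2CC[C@]1(C)OC(C)=O | target

**Total step count:** 10
**Longest linear sequence:** 10

**Steps most likely to fail**

Step 5 (dearomatizing ring closure held at one arm). The ipso closure is unprecedented in this setting: the arenium ion may rearomatize by a 1,2-shift, or the attack may go to the methoxy-bearing ortho carbon. In addition, the mono-cyclization is only statistical. Fallback: desymmetrize at the end instead of the start. It sets out from 8 and comes back at 19. Both arms are closed with 2.6 equiv TMSOTf (same work-up) to the C2-symmetric bis-dienone diol F1. KMnO4/NaIO4 with buffered decarboxylation gives the C2-symmetric diketone diol F2. A deficit of Zn/CH2Br2/TiCl4 methylenates one carbonyl to the mono-methylene keto diol F3 (F2 recovered). MeLi then Ac2O gives the triacetate F4. K2CO3/MeOH to about half conversion removes one secondary acetate and gives 19; the isomeric mono-alcohol and the diol are re-acetylated to F4 and recycled. This path also removes the oxidation beside an electron-rich arene (step 6) and the Lewis-acid exposure of the tertiary acetate (step 8), at the price of two statistical steps, the last one unselective between the two secondary acetates.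

Step 3 (double benzylic metalation of 4). Ring metalation ortho to OMe, deprotonation of the linker CH2 groups, or poor solubility of the dianion may interfere. Fallback: put the chain on the monomer under chelation control and form the linker last. It sets out from 2 and comes back at 7. Me2NH (THF, 0 °C) converts 2 into the benzylic amine F5. n-BuLi (Et2O, 0 °C) lithiates the aryl methyl group, which sits between the CH2NMe2 and OMe donors, and 5 alkylates it to the homogeranyl amine F6. ClCO2Et (toluene, 0 → 20 °C) cleaves the benzylic C–N bond and gives the benzylic chloride F7 without touching the olefins. Mg (0.55 equiv) in THF then couples two molecules of F7, as in step 2, and gives 7.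

Step 7 (methyl addition and acylation of a hindered tertiary alkoxide). Enolization, attack from the wrong face, or incomplete acylation are possible. Fallback: deliver the methyl carbon as an epoxide. It sets out from 12 and comes back at 14. Dimethylsulfoxonium methylide (Me3S(O)I, NaH, DMSO) adds its CH2 equatorially to give the spiro-epoxide F8 with axial oxygen. LiAlH4 at −20 °C opens only the unhindered CH2 terminus to the tertiary/secondary diol F9. Ac2O, Et3N and DMAP at 40 °C then give 14.

**Further compounds**
F1 | step 5 | C2-symmetric bis-dienone diol (both arms cyclized; C11 and C14 undefined) | C(CC12C=CC(=O)C(OC)=C1CC[C@H]3OC(C)(C)[C@H](O)CC[C@@]32C)C12C=CC(=O)C(OC)=C1CC[C@H]3OC(C)(C)[C@H](O)CC[C@@]32C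
F2 | step 5 | C2-symmetric 10,15-diketone 3,22-diol | O=C1CC[C@H]2OC(C)(C)[C@H](O)CC[C@]2(C)[C@H]1CC[C@@H]1[C@@]2(C)CC[C@@H](O)C(C)(C)O[C@@H]2CCC1=O
F3 | step 5 | mono-methylene keto diol | C=C1CC[C@H]2OC(C)(C)[C@H](O)CC[C@]2(C)[C@H]1CC[C@@H]1[C@@]2(C)CC[C@@H](O)C(C)(C)O[C@@H]2CCC1=O
F4 | step 5 | 3,15,22-triacetate of the 10-methylene compound | C=C1CC[C@H]2OC(C)(C)[C@H](OC(C)=O)CC[C@]2(C)[C@H]1CC[C@@H]1[C@@]2(C)CC[C@@H](OC(C)=O)C(C)(C)O[C@@H]2CC[C@]1(C)OC(C)=O
F5 | step 3 | 1-(3,4-dimethoxy-2-methylphenyl)-N,N-dimethylmethanamine | CN(C)Cc1ccc(OC)c(OC)c1C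
F6 | step 3 | 1-{2-[(3E)-4,8-dimethylnona-3,7-dien-1-yl]-3,4-dimethoxyphenyl}-N,N-dimethylmethanamine | CN(C)Cc1ccc(OC)c(OC)c1CC/C=C(\C)CCC=C(C)C
F7 | step 3 | 1-(chloromethyl)-2-[(3E)-4,8-dimethylnona-3,7-dien-1-yl]-3,4-dimethoxybenzene | ClCc1ccc(OC)c(OC)c1CC/C=C(\C)CCC=C(C)C
F8 | step 7 | C15 spiro-epoxide (axial oxygen) of the acetate-half bicycle, 22-hydroxy, arene arm with bis-epoxide | C1O[C@]12CC[C@H]3OC(C)(C)[C@H](O)CC[C@]3(C)[C@H]2CCc1ccc(OC)c(OC)c1CC[C@H]1O[C@]1(C)CC[C@H]1OC1(C)C
F9 | step 7 | (15S)-15-methyl-15,22-diol, arene arm with bis-epoxide | O[C@@]1(C)CC[C@H]2OC(C)(C)[C@H](O)CC[C@]2(C)[C@H]1CCc1ccc(OC)c(OC)c1CC[C@H]1O[C@]1(C)CC[C@H]1OC1(C)C
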